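The numbers in the tables were computed on assumed constants, noise included.

No rate constant is known for this flask, but one number read from the runs can stand in for the constants.

| setting | grey | ochre | flask |
|---|---|---|---|
| substrate | 0.050 M | 0.050 M | 0.050 M |
| reagent | 0.040 M | 0.040 M | 0.0400 M |
| free catalyst | 0.10 mM | 0.15 mM | 0.10 mM |
| remark | the very flask that is asked about, followed so far | run made earlier |  |
| time |  |  | 40 min |

grey run (percent of the substrate charged)

| time / min | target / % | substrate / % |
|---|---|---|
| 2.00 | 31.1 | 62.0 |
| 3.00 | 30.7 | 60.3 |
| 5.00 | 30.4 | 57.2 |
| 8.00 | 30.1 | 60.0 |
| 15.0 | 29.5 | 60.1 |
| 25.0 | 28.1 | 60.0 |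

ochre run (percent of the substrate charged)

| time / s | target / % | substrate / % |
|---|---|---|
| 10.0 | 27.9 | 63.8 |
| 12.0 | 29.7 | 62.3 |
| 20.0 | 33.2 | 52.2 |
| 30.0 | 35.7 | 51.4 |
| 50.0 | 38.5 | 49.9 |
| 80.0 | 37.5 | 47.4 |

(standard deviation of a reading: 1 percentage point)

- north: at 40 min add reagent, 50.0% of the amount charged, then wait 20 min
- north-west: change nothing and wait 20 min more
- south: at 40 min add free catalyst, 100% of the amount charged, then wait 20 min
- south-west: at 40 min take out 90% of the by-product then present, then wait 20 min

- additions leave the volume as it is

1. target, in percent of the substrate first charged, at 40 min
2. what to do for the largest gain in target; "none" if nothing gains more than 2 percentage points (north / north-west / south / south-west / none)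
3. target present, in percent of the substrate first charged, after north-west
4. target present, in percent of the substrate first charged, after south

1. Compare rates at one moment. Suppose each turnover competes with a loss of catalyst, and suppose the turnover rate goes with free substrate while the loss rate does not. Substrate used per catalyst lost then shrinks as substrate drifts down. Summed over the run, this makes −ln f proportional to the catalyst charged, where f is the fraction of charged substrate left at the stall. It is a pseudo-first-order decay, counted in catalyst lost instead of time.

2. The last grey readings give f = 0.600, so the stall exponent, −ln f, is 0.510. The last two ochre readings give f = 0.486, an exponent of 0.721. The exponents stand in the ratio 1.41, less than the catalyst ratio of 1.50, so I accept the rule as a close approximation.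

3. There are two ways to the grey target at 40 min. By balance, the late ochre readings give 0.740 of target per fraction of substrate consumed, and this gives 29.6% for grey. By a line through the first and last grey target readings, the result is 26.1%, lower than the balance. The line rests on a drop of 3 percentage points between two readings, each scattering by 1 point, and it runs 15.0 min past the last reading. So I commit to the balance, and to the same value after north-west.

4. South doubles the catalyst, so the exponent doubles. Then f = 0.360 and target is 47.3%. The rule holds no term for reagent or by-product, so I expect nothing from north or south-west, and I choose south.

5. The forecast gives 26.4% now, 24.1% after north-west and 35% after south, and it also chooses south. Its ground: “An equilibrium would give the same plateau, so the catalyst is dying (or being bound) rather than the reaction reaching equilibrium.” Its values lie below mine, both now and after south.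

6. The flask gives 29.5% now, 29.5% after north-west and 45.9% after south. The best option is south, with a gain of 16 points, more than any other option brings.

    2 free catalyst → spent catalyst B (k = 1130 L mol⁻¹ s⁻¹)
    reagent + free catalyst ⇌ catalyst intermediate A (K = 61.8 L mol⁻¹, k = 39000 L mol⁻¹ s⁻¹)
    target ⇌ isomer of the product (K = 0.350, k = 0.151 s⁻¹)
    catalyst intermediate A → spent catalyst A (k = 0.223 s⁻¹)
    catalyst intermediate C ⇌ free catalyst + target (K = 0.0260 M, k = 225 s⁻¹)
    substrate + catalyst intermediate A ⇌ catalyst intermediate B (K = 13.7 L mol⁻¹, k = 29000 L mol⁻¹ s⁻¹)
    catalyst intermediate B → by-product + catalyst intermediate C (k = 91.7 s⁻¹)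

Waiting changes nothing in the grey flask. There, at 40.0 min, free catalyst stands at 0%, spent catalyst A at 94.1% and spent catalyst B at 5.87%. Removing the reaction of catalyst intermediate A to spent catalyst A lifts grey target from 29.5% to 58.9%, a single effect and not the main reason. The doubled exponent gave 47.3% after south, against the 45.9% found.

On the neighbour charged with 2.5 × 10⁻⁵ M of free catalyst, the exponent scaled to its catalyst gives f = 0.880 and target 8.88%. The computed flask keeps 88% of its substrate and gives 9.25% target.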